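**Retrosynthetic overview**
- Feature: the vicinal carbinols C5 (angelate) and C6 (free OH) lie inside the ten-membered carbocycle C1–C10, between C4(=C15) and C7, the fusion carbon of the trans-fused γ-lactone ring C7–C11–C12(=O)–O–C8. The C5–C6 bond is therefore the ring-closing bond, made by reductive coupling of a C5 enal with a C6 aldehyde.
- Seco dialdehyde: the lactone ring is built first, with C8–O from a proline α-aminoxylation, then a Z-enoate and butenolide, then C6 from a trans conjugate addition of lithiated 1,3-dithiane at C7.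
- Chain: C2–C3 comes from α-selective addition of a nerol-derived allylbarium (C7–C10, C14, C1, C2; Z olefin from neryl acetate) to 2-(PMB-oxymethyl)acrolein (C3–C5, C15). C3 is fixed by CBS reduction and held as a TBS ether to the last step.
- Ring order: γ-lactone (step 12), ten-membered ring (step 17), epoxide (step 22). The C13 methylene, the C5 angelate and the C3 ketone follow the cyclisation.

Key step: step 17

Remark: germacrane numbering is used in all names. Neryl acetate is taken as the commercial form of nerol. C3 is a temporary stereocentre, made as the single 3R epimer so that the cyclisation substrate is one compound, and it is erased in step 24.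

**Fragment 1 (C3–C5, C15)**

Step 1
Reactants: 1 2-methylenepropane-1,3-diol
Product: 2 2-{[(4-methoxybenzyl)oxy]methyl}prop-2-en-1-ol
Conditions: NaH (1 equiv), PMBCl, Bu4NI (cat.), THF/DMF, 0 °C to rt
Reagents that add atoms: 4-methoxybenzyl chloride, COc1ccc(CCl)cc1
Why: Williamson etherification of the symmetric diol with one equivalent of alkoxide should give the mono-ether, separable from bis-ether and diol.

Step 2
Reactants: 2 2-{[(4-methoxybenzyl)oxy]methyl}prop-2-en-1-ol
Product: 3 2-{[(4-methoxybenzyl)oxy]methyl}prop-2-enal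
Conditions: MnO2, CH2Cl2, rt
Reagents that add atoms: none
Why: MnO2 oxidation of the primary allylic alcohol stops at the enal and leaves the PMB ether alone.

**Fragment 2 and chain assembly**

Step 3
Reactants: 4 neryl acetate
Product: 6 (2Z)-6,6-dimethoxy-3-methylhex-2-en-1-yl acetate, via aldehyde 5 (not isolated)
Conditions: O3 (1 equiv), NaHCO3, CH2Cl2/MeOH, −78 °C; Me2S, −78 °C to rt; then HC(OMe)3, TsOH·H2O (cat.), rt
Reagents that add atoms: trimethyl orthoformate, COC(OC)OC
Why: Ozonolysis is chemoselective for the electron-rich 6,7-olefin because the allylic acetate deactivates the 2,3-olefin, so the Z geometry is untouched, and acid-catalysed acetalisation then masks the aldehyde for the organometallic steps.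

Step 4
Reactants: 6 (2Z)-6,6-dimethoxy-3-methylhex-2-en-1-yl acetate
Product: 7 (2Z)-6,6-dimethoxy-3-methylhex-2-en-1-ol
Conditions: K2CO3 (cat.), MeOH, 0 °C to rt
Reagents that add atoms: none
Why: Base-catalysed transesterification removes the acetate while the acetal is stable to base.

Step 5
Reactants: 7 (2Z)-6,6-dimethoxy-3-methylhex-2-en-1-ol
Product: 9 (2Z)-1-chloro-6,6-dimethoxy-3-methylhex-2-ene, via allylic mesylate 8 (not isolated)
Conditions: MsCl, LiCl, 2,4,6-collidine, DMF, 0 °C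
Reagents that add atoms: lithium chloride, [Li+].[Cl-]
Why: Mesylation followed by SN2 displacement with chloride under collidine buffering should give the primary allylic chloride without allylic transposition, Z/E isomerisation or loss of the acetal.

Step 6
Reactants: 9 (2Z)-1-chloro-6,6-dimethoxy-3-methylhex-2-ene; 3 2-{[(4-methoxybenzyl)oxy]methyl}prop-2-enal
Product: 11 rac-(5Z)-9,9-dimethoxy-1-[(4-methoxybenzyl)oxy]-6-methyl-2-methylidenenon-5-en-3-ol, via allylbarium chloride 10 (not isolated)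
Conditions: activated Ba (from BaI2 and lithium biphenylide, Li(C12H10), THF, rt); 9, −78 °C; then 3, −78 °C; aq. NH4Cl
Reagents that add atoms: none
Why: Oxidative addition of activated barium gives an allylbarium that adds to aldehydes at its α-carbon with retention of the Z geometry at −78 °C (allylbarium carbonyl addition), forming C2–C3 by 1,2-addition to the enal; C3 forms without control and is corrected in steps 7 and 8.

Step 7
Reactants: 11 rac-(5Z)-9,9-dimethoxy-1-[(4-methoxybenzyl)oxy]-6-methyl-2-methylidenenon-5-en-3-ol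
Product: 12 (5Z)-9,9-dimethoxy-1-[(4-methoxybenzyl)oxy]-6-methyl-2-methylidenenon-5-en-3-one
Conditions: Dess–Martin periodinane, NaHCO3, CH2Cl2, 0 °C; used crude
Reagents that add atoms: none
Why: Dess–Martin oxidation under bicarbonate buffering converts the allylic alcohol into the enone without moving the skipped C1=C10 olefin into conjugation.

Step 8
Reactants: 12 (5Z)-9,9-dimethoxy-1-[(4-methoxybenzyl)oxy]-6-methyl-2-methylidenenon-5-en-3-one
Product: 13 (3R,5Z)-9,9-dimethoxy-1-[(4-methoxybenzyl)oxy]-6-methyl-2-methylidenenon-5-en-3-ol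
Conditions: (S)-Me-CBS oxazaborolidine [(3aS)-1-methyl-3,3-diphenyltetrahydro-1H,3H-pyrrolo[1,2-c][1,3,2]oxazaborole] (cat.), catecholborane, toluene, −78 °C
Reagents that add atoms: none
Why: In the Corey–Bakshi–Shibata reduction the ketone binds the oxazaborolidine with the 2-substituted alkenyl group as the large substituent, so the (S)-catalyst should deliver hydride to give the 3R alcohol, and catecholborane at −78 °C avoids hydroboration and 1,4-reduction.

Step 9
Reactants: 13 (3R,5Z)-9,9-dimethoxy-1-[(4-methoxybenzyl)oxy]-6-methyl-2-methylidenenon-5-en-3-ol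
Product: 14 (3R,5Z)-3-[(tert-butyldimethylsilyl)oxy]-9,9-dimethoxy-1-[(4-methoxybenzyl)oxy]-6-methyl-2-methylidenenon-5-ene
Conditions: TBSCl, imidazole, DMF, rt
Reagents that add atoms: tert-butyldimethylsilyl chloride, CC(C)(C)[Si](C)(C)Cl
Why: Standard silylation of the secondary allylic alcohol gives the TBS ether that carries C3 to the end of the route.

Step 10
Reactants: 14 (3R,5Z)-3-[(tert-butyldimethylsilyl)oxy]-9,9-dimethoxy-1-[(4-methoxybenzyl)oxy]-6-methyl-2-methylidenenon-5-ene
Product: 15 (4Z,7R)-7-[(tert-butyldimethylsilyl)oxy]-9-[(4-methoxybenzyl)oxy]-4-methyl-8-methylidenenon-4-enal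
Conditions: PPTS (cat.), acetone/H2O (9:1), 50 °C
Reagents that add atoms: water, O
Why: Mild acid hydrolysis cleaves the dimethyl acetal much faster than the secondary TBS ether or the PMB ether.

**Lactone ring and seco dialdehyde**

Step 11
Reactants: 15 (4Z,7R)-7-[(tert-butyldimethylsilyl)oxy]-9-[(4-methoxybenzyl)oxy]-4-methyl-8-methylidenenon-4-enal
Product: 17 methyl (2Z,4R,6Z,9R)-4-(anilinooxy)-9-[(tert-butyldimethylsilyl)oxy]-11-[(4-methoxybenzyl)oxy]-6-methyl-10-methylideneundeca-2,6-dienoate, via α-anilinooxy aldehyde 16 (not isolated)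
Conditions: L-proline (30 mol%), PhNO, MeCN, −20 °C; then added to (CF3CH2O)2P(O)CH2CO2Me, KN(SiMe3)2, 18-crown-6, THF, −78 °C
Reagents that add atoms: nitrosobenzene, O=Nc1ccccc1; methyl bis(2,2,2-trifluoroethyl)phosphonoacetate, COC(=O)CP(=O)(OCC(F)(F)F)OCC(F)(F)F
Why: The L-proline enamine of 15 attacks the nitroso oxygen (α-aminoxylation) on the face directed by the carboxylic acid, which should set C8 as R, and the labile aldehyde is olefinated at once under Still–Gennari conditions to give the Z-enoate needed for lactonisation.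

Step 12
Reactants: 17 methyl (2Z,4R,6Z,9R)-4-(anilinooxy)-9-[(tert-butyldimethylsilyl)oxy]-11-[(4-methoxybenzyl)oxy]-6-methyl-10-methylideneundeca-2,6-dienoate
Product: 19 (5R)-5-{(2Z,5R)-5-[(tert-butyldimethylsilyl)oxy]-7-[(4-methoxybenzyl)oxy]-2-methyl-6-methylidenehept-2-en-1-yl}furan-2(5H)-one, via hydroxy enoate 18 (not isolated)
Conditions: Zn, AcOH, THF, rt; then PPTS (cat.), CH2Cl2, rt
Reagents that add atoms: none
Why: Zinc in acetic acid cleaves the weak N–O bond reductively and the freed Z-γ-hydroxy ester lactonises to the butenolide without touching C8.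

Step 13
Reactants: 19 (5R)-5-{(2Z,5R)-5-[(tert-butyldimethylsilyl)oxy]-7-[(4-methoxybenzyl)oxy]-2-methyl-6-methylidenehept-2-en-1-yl}furan-2(5H)-one; 20 1,3-dithiane
Product: 23 (4S,5R)-4-(1,3-dithian-2-yl)-5-{(2Z,5R)-5-[(tert-butyldimethylsilyl)oxy]-7-[(4-methoxybenzyl)oxy]-2-methyl-6-methylidenehept-2-en-1-yl}dihydrofuran-2(3H)-one, via 2-lithio-1,3-dithiane 21 (not isolated), via lithium enolate 22 (not isolated)
Conditions: 20, n-BuLi, THF, −30 °C; HMPA, −78 °C; then 19, −78 °C; aq. NH4Cl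
Reagents that add atoms: none
Why: Michael addition of 2-lithio-1,3-dithiane in THF/HMPA should occur at C7 of the butenolide on the face opposite the C8 side chain, giving the trans-lactone (7S) after protonation of the enolate at C11.

Step 14
Reactants: 23 (4S,5R)-4-(1,3-dithian-2-yl)-5-{(2Z,5R)-5-[(tert-butyldimethylsilyl)oxy]-7-[(4-methoxybenzyl)oxy]-2-methyl-6-methylidenehept-2-en-1-yl}dihydrofuran-2(3H)-one
Product: 24 (4S,5R)-4-(1,3-dithian-2-yl)-5-{(2Z,5R)-5-[(tert-butyldimethylsilyl)oxy]-7-hydroxy-2-methyl-6-methylidenehept-2-en-1-yl}dihydrofuran-2(3H)-one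
Conditions: DDQ, CH2Cl2/pH 7 buffer, 0 °C
Reagents that add atoms: none
Why: DDQ oxidises the electron-rich PMB ether (benzylic hydride abstraction, then hydrolysis) faster than the dithiane and leaves the TBS ether intact.

Step 15
Reactants: 24 (4S,5R)-4-(1,3-dithian-2-yl)-5-{(2Z,5R)-5-[(tert-butyldimethylsilyl)oxy]-7-hydroxy-2-methyl-6-methylidenehept-2-en-1-yl}dihydrofuran-2(3H)-one
Product: 25 (4S,5R)-4-(1,3-dithian-2-yl)-5-{(2Z,5R)-5-[(tert-butyldimethylsilyl)oxy]-6-formyl-2-methylhepta-2,6-dien-1-yl}dihydrofuran-2(3H)-one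
Conditions: MnO2, CH2Cl2, rt
Reagents that add atoms: none
Why: MnO2 oxidises the primary allylic alcohol to the C5 enal and does not touch the dithiane or the lactone.

Step 16
Reactants: 25 (4S,5R)-4-(1,3-dithian-2-yl)-5-{(2Z,5R)-5-[(tert-butyldimethylsilyl)oxy]-6-formyl-2-methylhepta-2,6-dien-1-yl}dihydrofuran-2(3H)-one
Product: 26 (2R,3S)-2-{(2Z,5R)-5-[(tert-butyldimethylsilyl)oxy]-6-formyl-2-methylhepta-2,6-dien-1-yl}-5-oxooxolane-3-carbaldehyde (seco dialdehyde: C5 enal, C6 aldehyde)
Conditions: MeI, CaCO3, MeCN/H2O (9:1), 40 °C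
Reagents that add atoms: water, O
Why: S-Methylation and hydrolysis unmask the C6 aldehyde under near-neutral conditions, which avoids epimerisation at C7 and β-elimination of the lactone oxygen.

**Ring closure**

Step 17
Reactants: 26 (2R,3S)-2-{(2Z,5R)-5-[(tert-butyldimethylsilyl)oxy]-6-formyl-2-methylhepta-2,6-dien-1-yl}-5-oxooxolane-3-carbaldehyde
Product: 27 (1(10)Z,3R,5S,6S,7R,8R)-3-[(tert-butyldimethylsilyl)oxy]-5,6-dihydroxygermacra-1(10),4(15)-dien-12,8-olide
Conditions: TiCl3(DME)1.5, Zn–Cu couple, DME, reflux (pre-reduction); then 26 in DME by syringe pump at 25 °C (high dilution); aq. K2CO3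
Reagents that add atoms: none
Why: Low-valent titanium transfers one electron to each carbonyl, the two titanium-bound ketyls couple carbon to carbon on the metal and the titanium diolate is hydrolysed to the diol, the process stopping before deoxygenation because the temperature stays at 25 °C. The closest known reaction is the McMurry-type intramolecular pinacol coupling of dialdehydes, enals included, to medium- and large-ring 1,2-diols under slow addition. The ten-membered ring C1–C10 is closed by head-to-head ketyl–ketyl coupling of C5 with C6, a macrocyclisation templated by the metal and helped by two turn elements in the eight-atom tether, the 1(10)-Z olefin and the trans-lactone. C6 is controlled by C7: the ketyl is expected to react in the rotamer that places C5 anti to the lactone methylene C11 with its titanium-bound oxygen near the lactone ring oxygen on C8 (6S), and C5 is set relative to C6 by the preference of ten-membered titanium diolates for the trans (threo) arrangement (5S). The step needs coupling at the carbonyl carbon of the enal and not at C15, which the titanium–oxygen bond at C5 and the larger ring required by C15 coupling both favour, and ring closure over oligomerisation, which slow addition secures.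

**Endgame**

Step 18
Reactants: 27 (1(10)Z,3R,5S,6S,7R,8R)-3-[(tert-butyldimethylsilyl)oxy]-5,6-dihydroxygermacra-1(10),4(15)-dien-12,8-olide
Product: 28 5,6-O-isopropylidene derivative of 27 (configuration unchanged)
Conditions: 2,2-dimethoxypropane, PPTS (cat.), CH2Cl2, rt
Reagents that add atoms: 2,2-dimethoxypropane, COC(C)(C)OC
Why: Acid-catalysed transketalisation protects the trans-diol as the dioxolane so that the lactone can be enolised.

Step 19
Reactants: 28 5,6-O-isopropylidene derivative of 27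
Product: 32 5,6-O-isopropylidene-3-[(tert-butyldimethylsilyl)oxy]germacra-1(10),4(15),11(13)-trien-12,8-olide, via lithium enolate 29 (not isolated), via Mannich base 30 (not isolated), via ammonium iodide 31 (not isolated)
Conditions: LiN(i-Pr)2, THF, −78 °C; CH2=NMe2+ I−, −78 °C to rt; then MeI, MeOH/CH2Cl2, rt; then aq. NaHCO3, CH2Cl2
Reagents that add atoms: Eschenmoser's salt, C=[N+](C)C.[I-]
Why: Mannich alkylation of the lactone lithium enolate with Eschenmoser's salt (anti to the C7 substituent), exhaustive methylation and base-induced β-elimination of trimethylamine should give the α-methylene lactone (C11=C13), the C11 centre formed on the way being destroyed.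

Step 20
Reactants: 32 5,6-O-isopropylidene-3-[(tert-butyldimethylsilyl)oxy]germacra-1(10),4(15),11(13)-trien-12,8-olide
Product: 33 (1(10)Z,3R,5S,6S,7R,8R)-3-[(tert-butyldimethylsilyl)oxy]-5,6-dihydroxygermacra-1(10),4(15),11(13)-trien-12,8-olide
Conditions: AcOH/H2O/THF (3:1:1), 45 °C
Reagents that add atoms: none
Why: The strained trans-fused dioxolane is hydrolysed by aqueous acetic acid under conditions that a hindered secondary TBS ether should survive.

Step 21
Reactants: 33 (1(10)Z,3R,5S,6S,7R,8R)-3-[(tert-butyldimethylsilyl)oxy]-5,6-dihydroxygermacra-1(10),4(15),11(13)-trien-12,8-olide; 34 angelic acid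
Product: 36 (1(10)Z,3R,5S,6S,7R,8R)-5-angeloyloxy-3-[(tert-butyldimethylsilyl)oxy]-6-hydroxygermacra-1(10),4(15),11(13)-trien-12,8-olide, via mixed anhydride 35 (not isolated)
Conditions: 34, 2,4,6-trichlorobenzoyl chloride, Et3N, toluene, rt; then 33, toluene, 75 °C (no DMAP)
Reagents that add atoms: none
Why: Yamaguchi-type esterification through the mixed anhydride without DMAP transfers the angeloyl group without Z to E isomerisation, and the allylic C5 hydroxyl next to the trigonal C4 is expected to react before the C6 hydroxyl, which is flanked by the ring-fusion methine C7.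

Step 22
Reactants: 36 (1(10)Z,3R,5S,6S,7R,8R)-5-angeloyloxy-3-[(tert-butyldimethylsilyl)oxy]-6-hydroxygermacra-1(10),4(15),11(13)-trien-12,8-olide
Product: 37 (1S,3R,5S,6S,7R,8R,10R)-5-angeloyloxy-3-[(tert-butyldimethylsilyl)oxy]-1,10-epoxy-6-hydroxygermacra-4(15),11(13)-dien-12,8-olide
Conditions: m-CPBA, NaHCO3, CH2Cl2, 0 °C
Reagents that add atoms: 3-chloroperoxybenzoic acid, OOC(=O)c1cccc(Cl)c1
Why: Prilezhaev epoxidation is selective for the only electron-rich olefin (trisubstituted C1=C10; C4=C15 is deactivated by two allylic oxygens and both enoates are electron-poor), is stereospecific (Z olefin to cis epoxide) and is expected on the outer face of the olefin, anti to the C8–O bond, which corresponds to 1S,10R.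

Step 23
Reactants: 37 (1S,3R,5S,6S,7R,8R,10R)-5-angeloyloxy-3-[(tert-butyldimethylsilyl)oxy]-1,10-epoxy-6-hydroxygermacra-4(15),11(13)-dien-12,8-olide
Product: 38 (1S,3R,5S,6S,7R,8R,10R)-5-angeloyloxy-1,10-epoxy-3,6-dihydroxygermacra-4(15),11(13)-dien-12,8-olide
Conditions: Bu4NF, AcOH (1:1), THF, 0 °C to rt
Reagents that add atoms: none
Why: Fluoride cleaves the Si–O bond, and buffering with acetic acid protects the epoxide, the α-methylene lactone and the angelate from base and suppresses acyl migration.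

Step 24
Reactants: 38 (1S,3R,5S,6S,7R,8R,10R)-5-angeloyloxy-1,10-epoxy-3,6-dihydroxygermacra-4(15),11(13)-dien-12,8-olide
Product: 39 (1S,5S,6S,7R,8R,10R)-5-angeloyloxy-1,10-epoxy-6-hydroxy-3-oxogermacra-4(15),11(13)-dien-12,8-olide (CNP0348992.1)
Conditions: MnO2, CH2Cl2, rt
Reagents that add atoms: none
Why: MnO2 oxidises only the allylic C3 hydroxyl, giving the cross-conjugated enone and leaving the non-allylic C6 hydroxyl.

**Compound list**

1 | 2-methylenepropane-1,3-diol | C=C(CO)CO | starting material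
2 | 2-{[(4-methoxybenzyl)oxy]methyl}prop-2-en-1-ol | C=C(CO)COCc1ccc(OC)cc1 | intermediate
3 | 2-{[(4-methoxybenzyl)oxy]methyl}prop-2-enal | C=C(C=O)COCc1ccc(OC)cc1 | intermediate
4 | neryl acetate | CC(C)=CCC/C(C)=C\COC(C)=O | starting material
5 | (2Z)-3-methyl-6-oxohex-2-en-1-yl acetate | O=CCC/C(C)=C\COC(C)=O | intermediate
6 | (2Z)-6,6-dimethoxy-3-methylhex-2-en-1-yl acetate | COC(OC)CC/C(C)=C\COC(C)=O | intermediate
7 | (2Z)-6,6-dimethoxy-3-methylhex-2-en-1-ol | COC(OC)CC/C(C)=C\CO | intermediate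
8 | (2Z)-6,6-dimethoxy-3-methylhex-2-en-1-yl methanesulfonate | COC(OC)CC/C(C)=C\COS(C)(=O)=O | intermediate
9 | (2Z)-1-chloro-6,6-dimethoxy-3-methylhex-2-ene | COC(OC)CC/C(C)=C\CCl | intermediate
10 | [(2Z)-6,6-dimethoxy-3-methylhex-2-en-1-yl]barium chloride | COC(OC)CC/C(C)=C\C[Ba]Cl | intermediate
11 | rac-(5Z)-9,9-dimethoxy-1-[(4-methoxybenzyl)oxy]-6-methyl-2-methylidenenon-5-en-3-ol | COC(OC)CC/C(C)=C\CC(O)C(=C)COCc1ccc(OC)cc1 | intermediate
12 | (5Z)-9,9-dimethoxy-1-[(4-methoxybenzyl)oxy]-6-methyl-2-methylidenenon-5-en-3-one | COC(OC)CC/C(C)=C\CC(=O)C(=C)COCc1ccc(OC)cc1 | intermediate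
13 | (3R,5Z)-9,9-dimethoxy-1-[(4-methoxybenzyl)oxy]-6-methyl-2-methylidenenon-5-en-3-ol | COC(OC)CC/C(C)=C\C[C@@H](O)C(=C)COCc1ccc(OC)cc1 | intermediate
14 | TBS ether of 13 | COC(OC)CC/C(C)=C\C[C@@H](O[Si](C)(C)C(C)(C)C)C(=C)COCc1ccc(OC)cc1 | intermediate
15 | (4Z,7R)-7-[(tert-butyldimethylsilyl)oxy]-9-[(4-methoxybenzyl)oxy]-4-methyl-8-methylidenenon-4-enal | O=CCC/C(C)=C\C[C@@H](O[Si](C)(C)C(C)(C)C)C(=C)COCc1ccc(OC)cc1 | intermediate
16 | (2R,4Z,7R)-2-(anilinooxy) derivative of 15 | O=C[C@H](ONc1ccccc1)C/C(C)=C\C[C@@H](O[Si](C)(C)C(C)(C)C)C(=C)COCc2ccc(OC)cc2 | intermediate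
17 | methyl (2Z,4R,6Z,9R)-4-(anilinooxy)-9-[(tert-butyldimethylsilyl)oxy]-11-[(4-methoxybenzyl)oxy]-6-methyl-10-methylideneundeca-2,6-dienoate | COC(=O)/C=C\[C@H](ONc1ccccc1)C/C(C)=C\C[C@@H](O[Si](C)(C)C(C)(C)C)C(=C)COCc2ccc(OC)cc2 | intermediate
18 | methyl (2Z,4R,6Z,9R)-4-hydroxy analogue of 17 | COC(=O)/C=C\[C@H](O)C/C(C)=C\C[C@@H](O[Si](C)(C)C(C)(C)C)C(=C)COCc1ccc(OC)cc1 | intermediate
19 | (5R)-5-{(2Z,5R)-5-[(tert-butyldimethylsilyl)oxy]-7-[(4-methoxybenzyl)oxy]-2-methyl-6-methylidenehept-2-en-1-yl}furan-2(5H)-one | O=C1C=C[C@@H](C/C(C)=C\C[C@@H](O[Si](C)(C)C(C)(C)C)C(=C)COCc2ccc(OC)cc2)O1 | intermediate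
20 | 1,3-dithiane | C1CSCSC1 | starting material
21 | 2-lithio-1,3-dithiane | [Li]C1SCCCS1 | intermediate
22 | lithium enolate of 23 | C1(SCCCS1)[C@H]2C=C(O[Li])O[C@@H]2C/C(C)=C\C[C@@H](O[Si](C)(C)C(C)(C)C)C(=C)COCc3ccc(OC)cc3 | intermediate
23 | (4S,5R)-4-(1,3-dithian-2-yl) trans-lactone, C5 PMB ether | C1(SCCCS1)[C@H]2CC(=O)O[C@@H]2C/C(C)=C\C[C@@H](O[Si](C)(C)C(C)(C)C)C(=C)COCc3ccc(OC)cc3 | intermediate
24 | (4S,5R)-4-(1,3-dithian-2-yl) trans-lactone, C5 alcohol | C1(SCCCS1)[C@H]2CC(=O)O[C@@H]2C/C(C)=C\C[C@@H](O[Si](C)(C)C(C)(C)C)C(=C)CO | intermediate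
25 | (4S,5R)-4-(1,3-dithian-2-yl) trans-lactone, C5 enal | C1(SCCCS1)[C@H]2CC(=O)O[C@@H]2C/C(C)=C\C[C@@H](O[Si](C)(C)C(C)(C)C)C(=C)C=O | intermediate
26 | (2R,3S)-2-{(2Z,5R)-5-[(tert-butyldimethylsilyl)oxy]-6-formyl-2-methylhepta-2,6-dien-1-yl}-5-oxooxolane-3-carbaldehyde | O=C[C@H]1CC(=O)O[C@@H]1C/C(C)=C\C[C@@H](O[Si](C)(C)C(C)(C)C)C(=C)C=O | intermediate
27 | (1(10)Z,3R,5S,6S,7R,8R)-3-[(tert-butyldimethylsilyl)oxy]-5,6-dihydroxygermacra-1(10),4(15)-dien-12,8-olide | C1C(=O)O[C@@H]2C/C(C)=C\C[C@@H](O[Si](C)(C)C(C)(C)C)C(=C)[C@H](O)[C@@H](O)[C@@H]12 | intermediate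
28 | 5,6-O-isopropylidene derivative of 27 | C1C(=O)O[C@@H]2C/C(C)=C\C[C@@H](O[Si](C)(C)C(C)(C)C)C(=C)[C@@H]3OC(C)(C)O[C@H]3[C@@H]12 | intermediate
29 | lithium enolate of 28 | C1=C(O[Li])O[C@@H]2C/C(C)=C\C[C@@H](O[Si](C)(C)C(C)(C)C)C(=C)[C@@H]3OC(C)(C)O[C@H]3[C@@H]12 | intermediate
30 | 11-[(dimethylamino)methyl] derivative of 28 (C13 trans to C6) | CN(C)C[C@@H]1C(=O)O[C@@H]2C/C(C)=C\C[C@@H](O[Si](C)(C)C(C)(C)C)C(=C)[C@@H]3OC(C)(C)O[C@H]3[C@@H]12 | intermediate
31 | trimethylammonium iodide of 30 | C[N+](C)(C)C[C@@H]1C(=O)O[C@@H]2C/C(C)=C\C[C@@H](O[Si](C)(C)C(C)(C)C)C(=C)[C@@H]3OC(C)(C)O[C@H]3[C@@H]12.[I-] | intermediate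
32 | 5,6-O-isopropylidene-3-[(tert-butyldimethylsilyl)oxy]germacra-1(10),4(15),11(13)-trien-12,8-olide | C=C1C(=O)O[C@@H]2C/C(C)=C\C[C@@H](O[Si](C)(C)C(C)(C)C)C(=C)[C@@H]3OC(C)(C)O[C@H]3[C@@H]12 | intermediate
33 | (1(10)Z,3R,5S,6S,7R,8R)-3-[(tert-butyldimethylsilyl)oxy]-5,6-dihydroxygermacra-1(10),4(15),11(13)-trien-12,8-olide | C=C1C(=O)O[C@@H]2C/C(C)=C\C[C@@H](O[Si](C)(C)C(C)(C)C)C(=C)[C@H](O)[C@@H](O)[C@@H]12 | intermediate
34 | angelic acid, (Z)-2-methylbut-2-enoic acid | C/C=C(/C)C(=O)O | starting material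
35 | angelic 2,4,6-trichlorobenzoic anhydride | C/C=C(/C)C(=O)OC(=O)c1c(Cl)cc(Cl)cc1Cl | intermediate
36 | 5-O-angelate of 33 | C=C1C(=O)O[C@@H]2C/C(C)=C\C[C@@H](O[Si](C)(C)C(C)(C)C)C(=C)[C@H](OC(=O)/C(C)=C\C)[C@@H](O)[C@@H]12 | intermediate
37 | (1S,10R)-1,10-epoxide of 36 | C=C1C(=O)O[C@@H]2C[C@@]3(C)O[C@H]3C[C@@H](O[Si](C)(C)C(C)(C)C)C(=C)[C@H](OC(=O)/C(C)=C\C)[C@@H](O)[C@@H]12 | intermediate
38 | (1S,3R,5S,6S,7R,8R,10R)-5-angeloyloxy-1,10-epoxy-3,6-dihydroxygermacra-4(15),11(13)-dien-12,8-olide | C=C1C(=O)O[C@@H]2C[C@@]3(C)O[C@H]3C[C@@H](O)C(=C)[C@H](OC(=O)/C(C)=C\C)[C@@H](O)[C@@H]12 | intermediate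
39 | (1S,5S,6S,7R,8R,10R)-5-angeloyloxy-1,10-epoxy-6-hydroxy-3-oxogermacra-4(15),11(13)-dien-12,8-olide (CNP0348992.1) | C=C1C(=O)O[C@@H]2C[C@@]3(C)O[C@H]3CC(=O)C(=C)[C@H](OC(=O)/C(C)=C\C)[C@@H](O)[C@@H]12 | target

**Step count and risks**

Total steps: 24. Longest linear sequence: 22 steps (steps 3 to 24, from neryl acetate); fragment 1 takes 2 steps.

Steps most likely to fail:

1. Step 17. The delocalised enal ketyl may couple through C15 or between molecules, and facial discrimination at C6 or the threo preference at C5 may be poor. The fallback closes the same C5–C6 bond by a polar allylstannane addition and sets out from enal 25. Bu3SnLi (THF, −78 °C) adds 1,2 to the enal and the carbinol is capped with MOMCl/i-Pr2NEt to give the α-(methoxymethoxy)allylstannane F1 (both C5 epimers). BF3·OEt2 at −78 °C shifts tin to C15 to give the (Z)-γ-(methoxymethoxy)allylstannane F2. MeI/CaCO3 in aqueous MeCN then frees the C6 aldehyde, giving the stannyl aldehyde F3. BF3·OEt2 in dilute CH2Cl2 at −78 °C closes the ring by SE2' addition of the γ-alkoxyallylstannane to the aldehyde through an open transition state; this addition is syn (threo) selective and regenerates the C4=C15 methylene, giving the cyclised 5-O-methoxymethyl ether F4. Me2BBr (CH2Cl2, −78 °C) removes the MOM group and the route is rejoined at diol 27.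

2. Step 21. The two secondary hydroxyls may be acylated with poor discrimination, or the acyl group may migrate from O5 to O6. The fallback uses the allylic nature of C5 and sets out from diol 33. MnO2 oxidises only the allylic hydroxyl to the C5-keto C6-hydroxy enone F5. TESOTf/2,6-lutidine then caps the C6 hydroxyl to give the triethylsilyl ether F6. Luche reduction (NaBH4, CeCl3·7H2O, MeOH, −78 °C) returns the C5 alcohol F7, with hydride expected anti to the C6 silyloxy group (Felkin–Anh, threo). The only free hydroxyl is acylated as in step 21 to give the C6-silylated angelate F8, and PPTS/MeOH removes the triethylsilyl group selectively to rejoin the route at 36.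

3. Step 22. Oxygen delivery to C1=C10 may show poor or reversed facial selectivity. The fallback inverts the facial outcome through a halohydrin and sets out from 36. NBS in aqueous DME at 0 °C forms the bromonium ion on the face the peracid prefers, and water opens it at the tertiary C10 to give the bromohydrin F9 (Br at C1, OH at C10). Ag2O in CH2Cl2 closes the epoxide with inversion at C1, so the oxygen ends on the face opposite to direct epoxidation, and the route is rejoined at 37.

Further compounds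
F1 | step 17 | C5 α-(methoxymethoxy)(tributylstannyl)methyl derivative of 25 (C5 epimers) | C1(SCCCS1)[C@H]2CC(=O)O[C@@H]2C/C(C)=C\C[C@@H](O[Si](C)(C)C(C)(C)C)C(=C)C(OCOC)[Sn](CCCC)(CCCC)CCCC
F2 | step 17 | (Z)-γ-(methoxymethoxy)allylstannane (tin on C15), dithiane at C6 | C1(SCCCS1)[C@H]2CC(=O)O[C@@H]2C/C(C)=C\C[C@@H](O[Si](C)(C)C(C)(C)C)/C(C[Sn](CCCC)(CCCC)CCCC)=C/OCOC
F3 | step 17 | (Z)-γ-(methoxymethoxy)allylstannane with free C6 aldehyde | O=C[C@H]1CC(=O)O[C@@H]1C/C(C)=C\C[C@@H](O[Si](C)(C)C(C)(C)C)/C(C[Sn](CCCC)(CCCC)CCCC)=C/OCOC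
F4 | step 17 | 5-O-methoxymethyl ether of 27 | C1C(=O)O[C@@H]2C/C(C)=C\C[C@@H](O[Si](C)(C)C(C)(C)C)C(=C)[C@H](OCOC)[C@@H](O)[C@@H]12
F5 | step 21 | 5-oxo-6-hydroxy analogue of 33 | C=C1C(=O)O[C@@H]2C/C(C)=C\C[C@@H](O[Si](C)(C)C(C)(C)C)C(=C)C(=O)[C@@H](O)[C@@H]12
F6 | step 21 | 6-O-triethylsilyl ether of F5 | C=C1C(=O)O[C@@H]2C/C(C)=C\C[C@@H](O[Si](C)(C)C(C)(C)C)C(=C)C(=O)[C@@H](O[Si](CC)(CC)CC)[C@@H]12
F7 | step 21 | 6-O-triethylsilyl ether of 33 (5S alcohol) | C=C1C(=O)O[C@@H]2C/C(C)=C\C[C@@H](O[Si](C)(C)C(C)(C)C)C(=C)[C@H](O)[C@@H](O[Si](CC)(CC)CC)[C@@H]12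
F8 | step 21 | 6-O-triethylsilyl ether of 36 | C=C1C(=O)O[C@@H]2C/C(C)=C\C[C@@H](O[Si](C)(C)C(C)(C)C)C(=C)[C@H](OC(=O)/C(C)=C\C)[C@@H](O[Si](CC)(CC)CC)[C@@H]12
F9 | step 22 | 1-bromo-10-hydroxy bromohydrin of 36 | C=C1C(=O)O[C@@H]2C[C@@](C)(O)[C@H](Br)C[C@@H](O[Si](C)(C)C(C)(C)C)C(=C)[C@H](OC(=O)/C(C)=C\C)[C@@H](O)[C@@H]12
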